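**Retrosynthetic overview** (daucane numbering for the ring system)

1. Target ⇒ veratroyl ester on the secondary 6‑OH (last step) ⇒ 8α,9α‑epoxide by 6‑OH‑directed epoxidation ⇒ jaeschkeanadiol (dauc‑8‑ene‑4β,6α‑diol).
2. Jaeschkeanadiol ⇒ one cation–olefin bicyclisation of an acyclic C15 hydroxy keto allylsilane. It makes the two ring bonds of the presumed farnesyl → daucane cascade (C4–C5 and C1–C10), but is started at the C4 carbonyl, the carbon the natural cascade quenches with water, so the 4‑OH is formed in the ring closure and the 6‑OH is carried in.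
3. Ring order: no ring before this step; the five‑membered ring (C4–C5) and the seven‑membered ring (C1–C10) close together by anti addition across the E olefin (trans fusion); loss of silicon leaves the 8,9‑olefin.
4. Acyclic chain ⇒ asymmetric Nozaki–Hiyama–Kishi coupling (sets the carbinol that becomes C6) of a β‑silyl aldehyde (vinylsilane → Claisen) with an (E)‑vinyl iodide ketone (carboalumination → enolate alkylation).

Assumption: the ligand antipode in the coupling step is the one that gives the S carbinol (checked once by Mosher ester analysis, mirror ligand otherwise); the silicon‑bearing quaternary carbon is carried as a mixture because it becomes sp2 in the ring‑closing step.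

---

**Step 1**
Reactants: 1 but‑2‑yn‑1‑ol
Product: 2 (Z)‑3‑(triethylsilyl)but‑2‑en‑1‑ol
Conditions: Et3SiH (1.2 equiv), [Cp*Ru(MeCN)3]PF6 (1 mol%), CH2Cl2, 0 °C → rt
Reagents that add atoms: triethylsilane, CC[SiH](CC)CC
Why: Ruthenium‑catalysed trans‑hydrosilylation of a propargylic alcohol places silicon on the carbon remote from the hydroxyl with H and Si trans, giving the Z vinylsilane; no stereocentre is formed.

**Step 2**
Reactants: 2 (Z)‑3‑(triethylsilyl)but‑2‑en‑1‑ol; 3 butyl vinyl ether
Product: 5 racemic 3‑methyl‑3‑(triethylsilyl)pent‑4‑enal, via allyl vinyl ether 4 (not isolated)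
Conditions: 3 (solvent), Pd(OAc)2 (5 mol%), 1,10‑phenanthroline (5 mol%), 75 °C; then PhMe, 150 °C, sealed tube
Reagents that add atoms: none
Why: Palladium‑catalysed transfer vinylation followed by Claisen rearrangement joins the vinyl carbon to the silicon‑bearing olefin carbon and builds the quaternary Si/Me/vinyl carbon; it is racemic, which is acceptable because this centre becomes sp2 in step 7.

**Step 3**
Reactants: 6 prop‑2‑yn‑1‑ol
Product: 8 (E)‑3‑iodo‑2‑methylprop‑2‑en‑1‑ol, via alkenylalane 7 (not isolated)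
Conditions: Me3Al (3 equiv), Cp2ZrCl2 (0.25 equiv), CH2Cl2, 0 °C → rt; then I2, THF, −30 → 0 °C; aq. NaHCO3
Reagents that add atoms: trimethylaluminium, C[Al](C)C; iodine, II
Why: Zirconium‑catalysed syn carboalumination (Negishi) adds CH3 and Al cis across the alkyne with CH3 on the internal carbon, and iodinolysis with retention gives the E iodide that later fixes the E olefin of the cyclisation substrate.

**Step 4**
Reactants: 8 (E)‑3‑iodo‑2‑methylprop‑2‑en‑1‑ol
Product: 9 (E)‑3‑bromo‑1‑iodo‑2‑methylprop‑1‑ene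
Conditions: CBr4, PPh3, CH2Cl2, 0 °C
Reagents that add atoms: carbon tetrabromide, BrC(Br)(Br)Br
Why: Appel bromination of the primary allylic alcohol under neutral conditions leaves the olefin geometry and the vinyl iodide untouched.

**Step 5**
Reactants: 9 (E)‑3‑bromo‑1‑iodo‑2‑methylprop‑1‑ene; 10 3‑methylbutan‑2‑one
Product: 12 (E)‑7‑iodo‑2,6‑dimethylhept‑6‑en‑3‑one, via lithium enolate 11 (not isolated)
Conditions: LiN(iPr)2, THF, −78 °C, 10; then 9, −78 → 0 °C
Reagents that add atoms: none
Why: Kinetic deprotonation at the methyl group and SN2 alkylation by the allylic bromide (enolate alkylation) give the isopropyl ketone; the vinyl iodide is inert to the enolate.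

**Step 6**
Reactants: 5 racemic 3‑methyl‑3‑(triethylsilyl)pent‑4‑enal; 12 (E)‑7‑iodo‑2,6‑dimethylhept‑6‑en‑3‑one
Product: 14 (6E,8S)‑8‑hydroxy‑2,6,10‑trimethyl‑10‑(triethylsilyl)dodeca‑6,11‑dien‑3‑one (both C10 epimers), via trimethylsilyl ether 13 (not isolated)
Conditions: CrCl2 (10 mol%), NiCl2 (2 mol%), valinol‑derived oxazoline–sulfonamide ligand (Kishi type, 11 mol%), Mn (2 equiv), Me3SiCl (2 equiv), Et3N, MeCN, rt; then K2CO3, MeOH
Reagents that add atoms: none
Why: Asymmetric Nozaki–Hiyama–Kishi reaction, in which the alkenylchromium formed with retention of the E geometry adds only to the aldehyde (the isopropyl ketone is left alone) and the chiral chromium complex selects the aldehyde face to set C8 as S.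

**Step 7**
Reactants: 14 (6E,8S)‑8‑hydroxy‑2,6,10‑trimethyl‑10‑(triethylsilyl)dodeca‑6,11‑dien‑3‑one
Product: 16 jaeschkeanadiol [(1R,4R,5S,6S)‑dauc‑8‑ene‑4,6‑diol; 1β‑CH3, 4β‑OH, 5α‑H, 6α‑OH], via dichloroaluminium alkoxide 15 (not isolated)
Conditions: MeAlCl2 (3 equiv), CH2Cl2, −78 → −20 °C; aq. KNa tartrate
Reagents that add atoms: none
Why: Proposed new method: MeAlCl2 first turns the C8–OH into an O–AlCl2 group that chelates and activates the C3 ketone (chain numbering of 14); the E‑6,7‑olefin then adds through C7 to the carbonyl carbon on the side of the C8 oxygen while C12 of the allylsilane bonds to C6 on the opposite face (anti addition across the E olefin as in Stork–Eschenmoser polyene cyclisation, hence the trans fusion with 1β‑CH3 and 5α‑H), the 8S centre choosing the olefin face because its H lies in the olefin plane next to the C6 methyl (allylic 1,3‑strain) with its CH2 arm on the allylsilane side (gives 5S and 1R), the chelate placing the new tertiary OH on the same side of the five‑membered ring as the carbinol carbon (4R, 4β‑OH), and anti SE2′ loss of Et3Si (both C10 epimers converge since that carbon becomes sp2) leaving the 8,9‑olefin; the closest known reaction type is the MeAlCl2‑promoted ketone‑initiated cation–olefin bicyclisation of γ,δ‑unsaturated ketones bearing a second olefin (used for trans‑hydrindanones), here ended by an allylsilane as in allylsilane‑terminated polyene cyclisations.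

**Step 8**
Reactants: 16 jaeschkeanadiol
Product: 17 (1R,4R,5S,6S,8R,9S)‑8,9‑epoxydaucane‑4,6‑diol (8α,9α‑epoxyjaeschkeanadiol)
Conditions: VO(acac)2 (5 mol%), t‑BuOOH (1.5 equiv), CH2Cl2, 0 °C → rt
Reagents that add atoms: tert‑butyl hydroperoxide, CC(C)(C)OO
Why: Vanadium‑catalysed hydroxyl‑directed epoxidation, in which the homoallylic 6α‑OH binds the vanadium peroxide and delivers oxygen to the α face of the 8,9‑olefin (8R,9S), the tertiary 4β‑OH being too remote to direct.

**Step 9**
Reactants: 17 8α,9α‑epoxyjaeschkeanadiol; 18 3,4‑dimethoxybenzoyl chloride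
Product: 19 (1R,4R,5S,6S,8R,9S)‑8,9‑epoxy‑4‑hydroxydaucan‑6‑yl 3,4‑dimethoxybenzoate (target, CNP0251065.1)
Conditions: Et3N, DMAP (cat.), CH2Cl2, 0 °C → rt
Reagents that add atoms: none
Why: DMAP‑catalysed acyl transfer esterifies the only acylable hydroxyl, the secondary 6α‑OH, while the tertiary 4‑OH does not react and the epoxide is stable to the basic medium; no stereocentre is touched.

---

**Compound list**

1 | but‑2‑yn‑1‑ol | CC#CCO | starting material
2 | (Z)‑3‑(triethylsilyl)but‑2‑en‑1‑ol | OC/C=C(/C)[Si](CC)(CC)CC | intermediate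
3 | butyl vinyl ether | C=COCCCC | starting material
4 | triethyl[(2Z)‑4‑(ethenyloxy)but‑2‑en‑2‑yl]silane (allyl vinyl ether) | C=COC/C=C(/C)[Si](CC)(CC)CC | intermediate
5 | racemic 3‑methyl‑3‑(triethylsilyl)pent‑4‑enal | O=CCC(C)(C=C)[Si](CC)(CC)CC | intermediate
6 | prop‑2‑yn‑1‑ol | C#CCO | starting material
7 | alkenylalane: dimethyl[(1E)‑3‑(dimethylalumanyloxy)‑2‑methylprop‑1‑en‑1‑yl]alumane | C/C(CO[Al](C)C)=C\[Al](C)C | intermediate
8 | (E)‑3‑iodo‑2‑methylprop‑2‑en‑1‑ol | OC/C(C)=C/I | intermediate
9 | (E)‑3‑bromo‑1‑iodo‑2‑methylprop‑1‑ene | BrC/C(C)=C/I | intermediate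
10 | 3‑methylbutan‑2‑one | CC(=O)C(C)C | starting material
11 | lithium 3‑methylbut‑1‑en‑2‑olate (lithium enolate) | [Li]OC(=C)C(C)C | intermediate
12 | (E)‑7‑iodo‑2,6‑dimethylhept‑6‑en‑3‑one | CC(C)C(=O)CC/C(C)=C/I | intermediate
13 | trimethylsilyl ether of 14 | C=CC(C)([Si](CC)(CC)CC)C[C@H](O[Si](C)(C)C)/C=C(\C)CCC(=O)C(C)C | intermediate
14 | (6E,8S)‑8‑hydroxy‑2,6,10‑trimethyl‑10‑(triethylsilyl)dodeca‑6,11‑dien‑3‑one (C10 epimers) | C=CC(C)([Si](CC)(CC)CC)C[C@H](O)/C=C(\C)CCC(=O)C(C)C | intermediate
15 | dichloroaluminium alkoxide of 14 | C=CC(C)([Si](CC)(CC)CC)C[C@H](O[Al](Cl)Cl)/C=C(\C)CCC(=O)C(C)C | intermediate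
16 | jaeschkeanadiol, (1R,4R,5S,6S)‑dauc‑8‑ene‑4,6‑diol | O[C@H]2CC(C)=CC[C@@]3(C)CC[C@@](O)(C(C)C)[C@H]23 | intermediate
17 | (1R,4R,5S,6S,8R,9S)‑8,9‑epoxydaucane‑4,6‑diol | O[C@H]2C[C@@]3(C)O[C@H]3C[C@@]3(C)CC[C@@](O)(C(C)C)[C@H]23 | intermediate
18 | 3,4‑dimethoxybenzoyl chloride (veratroyl chloride) | COc1ccc(C(Cl)=O)cc1OC | starting material
19 | (1R,4R,5S,6S,8R,9S)‑8,9‑epoxy‑4‑hydroxydaucan‑6‑yl 3,4‑dimethoxybenzoate | COc1ccc(C(=O)O[C@H]2C[C@@]3(C)O[C@H]3C[C@@]3(C)CC[C@@](O)(C(C)C)[C@H]23)cc1OC | target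

---

**Totals:** 9 steps; longest linear sequence 7 steps (steps 3, 4, 5, 6, 7, 8, 9 from prop‑2‑yn‑1‑ol).

**Steps most likely to fail, each with a fallback**

Step 7 (bicyclisation). The first C–C bond closes a five‑membered ring through an endocyclic olefin, the allylic C8–O bond may ionise under the Lewis acid, and one C10 epimer may close more slowly than the other. The fallback sets out from 14 and comes back at 16. 14 is oxidised (Dess–Martin periodinane, CH2Cl2) to the enone (E)‑2,6,10‑trimethyl‑10‑(triethylsilyl)dodeca‑6,11‑diene‑3,8‑dione F1. F1 is closed in the opposite ring order by an enone‑initiated tandem Sakurai/aldol reaction (TiCl4, CH2Cl2, −78 °C): the allylsilane adds to the complexed enone to form the seven‑membered ring, and the titanium enolate then adds to the isopropyl ketone to give 4β‑hydroxy‑5α‑dauc‑8‑en‑6‑one F2. Reduction with Me4NBH(OAc)3 (hydride delivered from the 4β‑OH, 1,3‑anti) gives the diol. Because C8 is planar in F1, this detour gives the racemate; the mirror diol ent‑jaeschkeanadiol F3 is removed on a chiral stationary phase to leave 16. The ring fusion of F2 must be checked, because stepwise aldol closure can also give the cis‑fused isomer.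

Step 6 (asymmetric coupling). The level and sense of induction with a β‑quaternary aldehyde are uncertain. The fallback sets out from 5 and 12 and comes back at 14. The two are coupled without ligand (CrCl2 in excess, NiCl2 cat., DMSO) to racemic (6E)‑8‑hydroxy‑2,6,10‑trimethyl‑10‑(triethylsilyl)dodeca‑6,11‑dien‑3‑one F4. F4 is resolved by Sharpless kinetic resolution (Ti(OiPr)4, D‑(−)‑diisopropyl tartrate, t‑BuOOH 0.6 equiv, 4 Å sieves, CH2Cl2, −20 °C). The 8R enantiomer is consumed as (6S,7S,8R)‑6,7‑epoxy‑8‑hydroxy‑2,6,10‑trimethyl‑10‑(triethylsilyl)dodec‑11‑en‑3‑one F5, and unreacted 14 (8S) is recovered.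

Step 8 (directed epoxidation). The vanadium Lewis acid may trigger attack of the 4‑OH on the new epoxide, or the direction by the homoallylic OH may be weak. The fallback sets out from 16 and comes back at 19. 16 is acylated first (18, Et3N, DMAP, CH2Cl2) to jaeschkeanadiol 6‑O‑veratrate F6. F6 is then epoxidised under buffered, non‑coordinating conditions (3‑chloroperbenzoic acid, NaHCO3, CH2Cl2, 0 °C). The peracid is expected to approach the α face, away from the β angular methyl, and any β‑epoxide is removed by chromatography.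

---

**Further compounds**

F1 | step 7 | (E)‑2,6,10‑trimethyl‑10‑(triethylsilyl)dodeca‑6,11‑diene‑3,8‑dione | C=CC(C)([Si](CC)(CC)CC)CC(=O)/C=C(\C)CCC(=O)C(C)C
F2 | step 7 | 4β‑hydroxy‑5α‑dauc‑8‑en‑6‑one (formed as the racemate, needed enantiomer drawn) | O=C2CC(C)=CC[C@@]3(C)CC[C@@](O)(C(C)C)[C@H]23
F3 | step 7 | ent‑jaeschkeanadiol, (1S,4S,5R,6R)‑dauc‑8‑ene‑4,6‑diol | O[C@@H]2CC(C)=CC[C@]3(C)CC[C@](O)(C(C)C)[C@@H]23
F4 | step 6 | racemic (6E)‑8‑hydroxy‑2,6,10‑trimethyl‑10‑(triethylsilyl)dodeca‑6,11‑dien‑3‑one | C=CC(C)([Si](CC)(CC)CC)CC(O)/C=C(\C)CCC(=O)C(C)C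
F5 | step 6 | (6S,7S,8R)‑6,7‑epoxy‑8‑hydroxy‑2,6,10‑trimethyl‑10‑(triethylsilyl)dodec‑11‑en‑3‑one | CC(C)C(=O)CC[C@]1(C)O[C@H]1[C@H](O)CC(C)(C=C)[Si](CC)(CC)CC
F6 | step 8 | jaeschkeanadiol 6‑O‑veratrate, (1R,4R,5S,6S)‑4‑hydroxydauc‑8‑en‑6‑yl 3,4‑dimethoxybenzoate | COc1ccc(C(=O)O[C@H]2CC(C)=CC[C@@]3(C)CC[C@@](O)(C(C)C)[C@H]23)cc1OC
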